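Readings and results were computed for substances that don't exist.

Isomerisation cannot change the sum [target] + [isomer of the product], and I take it as the invariant here because the isomer of the product appears after the target. The sum grows by fresh target alone, and the isomer-to-target exchange then redistributes it.

| flask | starting material | partner | reagent | remark | time |
|---|---|---|---|---|---|
| red | 0.20 M | 0.24 M | 0.60 M | run made earlier |  |
| green | 0.20 M | 0.12 M | 0.60 M | run made earlier |  |
| Sunday's | 0.20 M | 0.240 M (fed, over 40 h) | 0.600 M | all else is in the flask from the start; the feed brings no volume worth counting | 3.0 d |
| Thursday's | 0.20 M | 0.240 M | 0.600 M | everything together at the start | 3.0 d |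
| Friday's | 0.20 M (fed, over 40 h) | 0.240 M | 0.600 M | all else is in the flask from the start; the feed brings no volume worth counting | 3.0 d |

- red (time / h: target / %, isomer of the product / %): 2.50: 0.5, 1.0; 6.00: 5.2, 1.0; 12.0: 16.8, 5.3; 20.0: 27.8, 11.8; 25.0: 32.8, 16.1; 30.0: 35.8, 18.8; 40.0: 41.6, 23.5
- green (time / h: target / %, isomer of the product / %): 1.50: 0, 0; 2.50: 0.9, 0; 4.00: 2.8, 0; 6.00: 3.4, 1.4; 10.0: 7.5, 2.0; 15.0: 11.5, 3.7; 20.0: 14.9, 7.8

(scatter of a reading: 0.5 percentage points)

- the flask with the highest share of target in target plus isomer of the product ("all alike" if they lie within 1.5 percentage points) (Sunday's / Thursday's / Friday's / all alike)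
- share of target in target plus isomer of the product at the end, Sunday's
- share of target in target plus isomer of the product at the end, Thursday's
- share of target in target plus isomer of the product at the end, Friday's

The bench rule says that a relaxed pair shows its equilibrium share whatever the order of addition, so I treat that share as the large term and reckon the small one. Fresh target gives the share a lead, which follows the growth of the sum relative to the sum. Growth follows the rest, meaning the charge not yet in the pair, so the lead goes as rest over made.

The red run gives a share of 65.6% at 30.0 h with rest over made 0.832, then 63.9% at 40.0 h with 0.536. The lead coefficient, share gained per unit of rest over made, is therefore 0.0564, and the base share reads 60.9%, both carrying the scatter.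

The rest in the red run decays at 0.0263 h⁻¹. Thursday's has the red charge, so its ratio at the end is 0.177. As an assumption of mine, not a reading, I let Sunday's fed partner cost half of its feed time, which gives Sunday's a ratio of 0.341. The two runs share one charge of starting material, so they tell me nothing about feeding it, and for Friday's I simply try both cases, the same delay and no delay.

The border is the margin over the coefficient, 0.266, and the gap of 0.164 is smaller. I reckon 61.9% for Thursday's and 62.8% for Sunday's, and Friday's takes one of these two values in my two trials, so I count the flasks as alike.

The forecast, “which suggests reversible target ⇌ isomer”, gives 63% for Sunday's, 62% for Thursday's, 63% for Friday's, and all alike.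

The flasks give 63.9%, 63.1% and 63.2%: all alike.

    starting material + reagent → open intermediate (k = 0.470 M⁻¹ h⁻¹)
    reagent + partner → second intermediate (k = 0.0820 M⁻¹ h⁻¹)
    open intermediate + second intermediate → target (k = 1.00 M⁻¹ h⁻¹)
    target ⇌ isomer of the product (K = 0.600, k = 0.110 h⁻¹)

Taking away the reverse step, isomer of the product to target, turns Thursday's share most, from 63.1% to 5.42%. The coefficient then reads the simulated rests. Sunday's holds 28.4% as open intermediate, so its ratio is 0.397 and the reckoned share 63.1%, against 63.9% in the flask. Thursday's flask read at 30 h holds 44.5% as open intermediate, so its ratio is 0.828, the reckoned share is 65.6%, and the flask gives 65.8%.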